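A direct plan would go through a chalcone: 3-acetoxy-2,4,5-trimethoxybenzaldehyde A1 would be condensed (KOH) with 2-hydroxy-4,6-bis(benzyloxy)acetophenone A2 to the 2'-hydroxychalcone A3, ring C would be closed oxidatively (I2, DMSO, 130 °C) to the 5,7-bis(benzyloxy)flavone A4, and hydrogenolysis would free the two hydroxyls of ring A.
Its weakest points would be:
(a) the oxidative closure of ring C, which would leave to chance whether the phenol adds 6-endo (flavone) or 5-exo (aurone), and would expose two very electron-rich rings and a free phenol to iodine and HI at 130 °C (ring iodination, loss of the 5-O-benzyl group);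
(b) the final hydrogenolysis, which would be run on the most precious material only to remove protecting groups that first had to be put on A2, with the C2=C3 bond of the pyranone at risk of reduction;
(c) the aldol condensation, in which A1 would lose its acetate and react as an electron-rich phenoxide aldehyde, slowly and under a large excess of hydroxide.

**Plan of the new route**
The retrosynthesis cuts ring A instead of ring C: C5–C6 and C7–C8 are opened (two Claisen condensations), which leads back to the 4-pyranone ester 11 (rings B and C only) and an acetyl unit.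
Feature used: ring A is a phloroglucinol ring. Its oxygens on C5, C7 and C8a (O1) stand 1,3 to one another, so it is the enol form of a cyclohexane-1,3,5-trione. C5 and C7 can therefore enter as the carbonyl carbons of an ester and an acetyl group, and C8, C8a and C4a as the methyl group, C2 and C3 of a 2-methyl-4-pyranone-3-carboxylate.
Compound 11 is cut at C4–C4a and O1–C8a (flavone numbering) into an aroylketene and an acetoacetate enol ether. The C1'–C2 bond comes from a Friedel–Crafts acylation, the 3'-oxygen from ortho-lithiation between two methoxy groups.
The rings arise in the order B (bought), C (step 4), A (step 5, last).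
No chalcone is made and every carbon enters at its final oxidation level, so no oxidative closure is needed. Ring A never carries a protecting group because its hydroxyls are formed only in the last step, so nothing is hydrogenolysed and the last step gives the target itself.

Key step: step 5

Remark on the chemistry: the 3'-hydroxyl, a hindered phenol between two methoxy groups, is carried unprotected from 7 on. It should add to acylketenes only reversibly, and in step 5 it is simply a phenoxide.

Step 1
Reactants: 1 1,2,4-trimethoxybenzene
Product: 4 2,3,6-trimethoxyphenol, via (2,3,6-trimethoxyphenyl)lithium 2 (not isolated), via dimethyl (2,3,6-trimethoxyphenyl)boronate 3 (not isolated)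
Conditions: n-BuLi, THF, 0 → 23 °C; B(OMe)3, −78 → 23 °C; AcOH, 30% H2O2, 0 → 23 °C
Reagents that add atoms: hydrogen peroxide (OO); n-butyllithium ([Li]CCCC) and trimethyl borate (COB(OC)OC) leave atoms only in intermediates 2 and 3
Why: Directed ortho-metalation should remove the C3–H of 1 that lies between two methoxy groups, and borylation followed by peroxide oxidation (1,2-shift of the aryl group from boron to oxygen) puts the hydroxyl on that carbon; no stereocentre is formed.

Step 2
Reactants: 4 2,3,6-trimethoxyphenol
Product: 5 2,3,6-trimethoxyphenyl acetate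
Conditions: Ac2O, pyridine, DMAP (cat.), 23 °C
Reagents that add atoms: acetic anhydride (CC(=O)OC(C)=O)
Why: O-acylation (nucleophilic catalysis by DMAP for the doubly ortho-substituted phenol) turns the strongest donor of the ring into a weak one, so that the methoxy groups direct the Friedel–Crafts acylation of step 3.

Step 3
Reactants: 5 2,3,6-trimethoxyphenyl acetate
Product: 7 ethyl 3-(3-hydroxy-2,4,5-trimethoxyphenyl)-3-oxopropanoate, via acetoxy keto ester 6 (not isolated)
Conditions: ClC(O)CH2CO2Et (1.3 equiv), TiCl4 (2.5 equiv), CH2Cl2, −10 → 0 °C; ice, 1 M HCl; then crude 6: HCl (cat.), EtOH, 50 °C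
Reagents that add atoms: ethyl 3-chloro-3-oxopropanoate, i.e. ethyl malonyl chloride (CCOC(=O)CC(Cl)=O)
Why: Friedel–Crafts acylation should take place at the one free position of 5 that is ortho to a methoxy group and para to another, in preference to the position para to the weakly donating acetoxy group, and acid-catalysed transesterification with ethanol then removes the acetate from crude 6 without changing the ethyl ester.

Step 4
Reactants: 7 ethyl 3-(3-hydroxy-2,4,5-trimethoxyphenyl)-3-oxopropanoate; 8 ethyl (E)-3-ethoxybut-2-enoate
Product: 11 ethyl 6-(3-hydroxy-2,4,5-trimethoxyphenyl)-2-methyl-4-oxo-4H-pyran-3-carboxylate, via aroylketene 9 (not isolated), via dihydropyranone cycloadduct 10 (not isolated)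
Conditions: 8 (10 equiv, as solvent), 165 °C, slow addition of 7, EtOH distilled off; then TsOH (cat.), toluene, 80 °C
Reagents that add atoms: none
Why: Acylketene hetero-Diels–Alder reaction: above 150 °C the β-keto ester 7 should lose ethanol to give aroylketene 9 (the pathway of thermal transacetoacetylation), whose oxadiene adds the enol ether 8 with the ketene carbon bonding to the ester-bearing carbon of 8 and the aroyl oxygen to its ethoxy carbon, so that loss of ethanol from 10 (two transient stereocentres, both destroyed) leaves the 4-pyranone with the ester at C3 next to the methyl at C2; ethanol is the only by-product and merely returns 9 to 7.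

Step 5
Reactants: 11 ethyl 6-(3-hydroxy-2,4,5-trimethoxyphenyl)-2-methyl-4-oxo-4H-pyran-3-carboxylate
Product: 15 5,7,3'-trihydroxy-2',4',5'-trimethoxyflavone, via dilithio extended enolate 12 (not isolated), via lithiated Weinreb adduct 13 (not isolated), via keto ester 14 (not isolated)
Conditions: LiN(i-Pr)2 (2.2 equiv), THF, −78 °C; MeC(O)N(OMe)Me (1.2 equiv), −78 → −40 °C; LiN(i-Pr)2 (2.5 equiv), −78 → 23 °C; then 1 M HCl
Reagents that add atoms: N-methoxy-N-methylacetamide (CC(=O)N(C)OC)
Why: Proposed new method: the first charge of base removes the phenol proton and one proton of the C2 methyl of 11 (acidified through C2=C3 by both the ring ketone and the ester), and the extended enolate 12 is acylated at its exocyclic carbon by the Weinreb amide to give adduct 13, which cannot be acylated twice; the second charge collapses 13 to the enolate of 14 and removes a proton from its terminal methyl, and this dianion attacks the neighbouring ester carbonyl, after which loss of ethoxide and enolisation leave ring A as an aromatic phenoxide. The closest known reaction type is the lateral lithiation–acylation–Claisen sequence that converts ortho-toluate esters into naphthalene-1,3-diols, together with the ester condensations of 2-methyl-4-pyranones at the methyl group; it has not been shown on a 2-methyl-4-pyranone-3-carboxylate, hence the label. Ring A is closed at C5–C6 by a 6-exo-trig Dieckmann-type attack of the C6 enolate carbon on the ester carbon, C7–C8 having been formed intermolecularly just before, and ring C is not touched. No stereocentre arises. The step needs 12 to react through its exocyclic carbon and not through oxygen or C3, which is secured by the choice of a Weinreb amide (acylation at carbon, no double addition) and by the fact that only exocyclic attack restores the aromatic 4-pyranone; it also needs the pyranone to resist addition of the base, which its anionic state should provide. Aromatisation to the polyphenoxide makes the sequence irreversible and delivers all three hydroxyls free, so no deprotection follows.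

**Compound list**
1 | 1,2,4-trimethoxybenzene | COc1ccc(OC)c(OC)c1 | starting material
2 | (2,3,6-trimethoxyphenyl)lithium (not isolated) | COc1ccc(OC)c([Li])c1OC | intermediate
3 | dimethyl (2,3,6-trimethoxyphenyl)boronate (not isolated) | COc1ccc(OC)c(B(OC)OC)c1OC | intermediate
4 | 2,3,6-trimethoxyphenol | COc1ccc(OC)c(O)c1OC | intermediate
5 | 2,3,6-trimethoxyphenyl acetate | COc1ccc(OC)c(OC(C)=O)c1OC | intermediate
6 | ethyl 3-(3-acetoxy-2,4,5-trimethoxyphenyl)-3-oxopropanoate (not isolated) | COc1cc(C(=O)CC(=O)OCC)c(OC)c(OC(C)=O)c1OC | intermediate
7 | ethyl 3-(3-hydroxy-2,4,5-trimethoxyphenyl)-3-oxopropanoate | COc1cc(C(=O)CC(=O)OCC)c(OC)c(O)c1OC | intermediate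
8 | ethyl (E)-3-ethoxybut-2-enoate | CCO/C(C)=C/C(=O)OCC | starting material
9 | 3-(3-hydroxy-2,4,5-trimethoxyphenyl)-3-oxoprop-1-en-1-one (aroylketene, not isolated) | COc1cc(C(=O)C=C=O)c(OC)c(O)c1OC | intermediate
10 | ethyl 2-ethoxy-6-(3-hydroxy-2,4,5-trimethoxyphenyl)-2-methyl-4-oxo-3,4-dihydro-2H-pyran-3-carboxylate (racemic mixture of diastereomers, not isolated) | CCOC(=O)C1C(=O)C=C(c2cc(OC)c(OC)c(O)c2OC)OC1(C)OCC | intermediate
11 | ethyl 6-(3-hydroxy-2,4,5-trimethoxyphenyl)-2-methyl-4-oxo-4H-pyran-3-carboxylate | CCOC(=O)c1c(C)oc(-c2cc(OC)c(OC)c(O)c2OC)cc1=O | intermediate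
12 | dilithium salt of 11: lithium phenoxide and 2-(lithiomethyl) extended enolate (not isolated) | CCOC(=O)c1c(C[Li])oc(-c2cc(OC)c(OC)c(O[Li])c2OC)cc1=O | intermediate
13 | ethyl 2-[2-(lithiooxy)-2-[methoxy(methyl)amino]propyl]-6-(3-lithiooxy-2,4,5-trimethoxyphenyl)-4-oxo-4H-pyran-3-carboxylate (racemic, not isolated) | CCOC(=O)c1c(CC(C)(O[Li])N(C)OC)oc(-c2cc(OC)c(OC)c(O[Li])c2OC)cc1=O | intermediate
14 | ethyl 6-(3-hydroxy-2,4,5-trimethoxyphenyl)-4-oxo-2-(2-oxopropyl)-4H-pyran-3-carboxylate (in the flask as its lithium enolates, not isolated) | CCOC(=O)c1c(CC(C)=O)oc(-c2cc(OC)c(OC)c(O)c2OC)cc1=O | intermediate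
15 | 5,7-dihydroxy-2-(3-hydroxy-2,4,5-trimethoxyphenyl)-4H-chromen-4-one, i.e. 5,7,3'-trihydroxy-2',4',5'-trimethoxyflavone (achiral) | COc1cc(-c2cc(=O)c3c(O)cc(O)cc3o2)c(OC)c(O)c1OC | target

Total step count: 5. Longest linear sequence: 5 steps (1 → 4 → 5 → 7 → 11 → 15).

**Steps most likely to fail**

1. Step 5 (Proposed new method). The extended enolate 12 is stabilised and may add too slowly to the amide or be acylated on oxygen. The polyanion formed with the second charge of base may precipitate before the ring closes, or the amide base may open the pyranone. The fallback uses known chemistry, sets out from 7 and comes back at 15. Ring A would then not be built but bought as phloroglucinol (benzene-1,3,5-triol), which would be heated with 7 without solvent at 240 °C (or under microwave irradiation) in a Mentzer-type condensation. Aroylketene 9 should acylate a ring carbon of phloroglucinol to give 1-(3-hydroxy-2,4,5-trimethoxyphenyl)-3-(2,4,6-trihydroxyphenyl)propane-1,3-dione F1, which should lose water by attack of an ortho hydroxyl on the aryl ketone to give 15 directly. No protecting group is needed because the three free ring positions of phloroglucinol are equivalent.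

2. Step 4. Dimerisation of the aroylketene, or its capture by the enol of unreacted 7, may outrun the cycloaddition to the only moderately nucleophilic push–pull enol ether; the active methylene of 7 may also condense with 8. The fallback sets out from 7 and comes back at 11. It replaces the high-temperature cycloaddition by a stepwise polar acylation of an enamine with a separate ring closure. Saponification (NaOH, H2O, 0 °C, cold acidification) would give 3-(3-hydroxy-2,4,5-trimethoxyphenyl)-3-oxopropanoic acid F2. Acetone, Ac2O and catalytic H2SO4 would convert F2 into 6-(3-acetoxy-2,4,5-trimethoxyphenyl)-2,2-dimethyl-4H-1,3-dioxin-4-one F3, the phenol being acetylated in the same operation. F3 should release its acylketene already at 110 °C in toluene, where it is captured at carbon by the far more nucleophilic enamine ethyl 3-(pyrrolidin-1-yl)but-2-enoate. This would give ethyl 2-[3-(3-acetoxy-2,4,5-trimethoxyphenyl)-3-oxopropanoyl]-3-(pyrrolidin-1-yl)but-2-enoate F4. HCl in ethanol at 60 °C would then close the pyranone with loss of pyrrolidine and remove the acetate to give 11.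

3. Step 3. The enolisable, chelating acid chloride may acylate sluggishly, so that long exposure to TiCl4 cleaves the methoxy group ortho to the new ketone or shifts the acetyl group onto the ring, and regiocontrol may erode. The fallback sets out from 5 and comes back at 6. The carbonyl carbon alone would be introduced with the small, reactive Rieche electrophile (Cl2CHOMe, TiCl4, CH2Cl2, −10 °C, aqueous work-up) to give 3-acetoxy-2,4,5-trimethoxybenzaldehyde F5 (identical with A1). Roskamp homologation with ethyl diazoacetate and catalytic SnCl2 in CH2Cl2 at 23 °C would then convert the aldehyde into the β-keto ester 6, which continues with the ethanolysis of step 3.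

**Further compounds**
F1 | step 5 | 1-(3-hydroxy-2,4,5-trimethoxyphenyl)-3-(2,4,6-trihydroxyphenyl)propane-1,3-dione | COc1cc(C(=O)CC(=O)c2c(O)cc(O)cc2O)c(OC)c(O)c1OC
F2 | step 4 | 3-(3-hydroxy-2,4,5-trimethoxyphenyl)-3-oxopropanoic acid | COc1cc(C(=O)CC(=O)O)c(OC)c(O)c1OC
F3 | step 4 | 6-(3-acetoxy-2,4,5-trimethoxyphenyl)-2,2-dimethyl-4H-1,3-dioxin-4-one | COc1cc(C2=CC(=O)OC(C)(C)O2)c(OC)c(OC(C)=O)c1OC
F4 | step 4 | ethyl 2-[3-(3-acetoxy-2,4,5-trimethoxyphenyl)-3-oxopropanoyl]-3-(pyrrolidin-1-yl)but-2-enoate (double-bond isomers interconvert) | CCOC(=O)C(C(=O)CC(=O)c1cc(OC)c(OC)c(OC(C)=O)c1OC)=C(C)N1CCCC1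
F5 | step 3 | 3-acetoxy-2,4,5-trimethoxybenzaldehyde | COc1cc(C=O)c(OC)c(OC(C)=O)c1OC
A1 | direct plan | 3-acetoxy-2,4,5-trimethoxybenzaldehyde | COc1cc(C=O)c(OC)c(OC(C)=O)c1OC
A2 | direct plan | 1-[2,4-bis(benzyloxy)-6-hydroxyphenyl]ethan-1-one | CC(=O)c1c(O)cc(OCc2ccccc2)cc1OCc1ccccc1
A3 | direct plan | (E)-1-[2,4-bis(benzyloxy)-6-hydroxyphenyl]-3-(3-hydroxy-2,4,5-trimethoxyphenyl)prop-2-en-1-one | COc1cc(/C=C/C(=O)c2c(O)cc(OCc3ccccc3)cc2OCc2ccccc2)c(OC)c(O)c1OC
A4 | direct plan | 5,7-bis(benzyloxy)-2-(3-hydroxy-2,4,5-trimethoxyphenyl)-4H-chromen-4-one | COc1cc(-c2cc(=O)c3c(OCc4ccccc4)cc(OCc4ccccc4)cc3o2)c(OC)c(O)c1OC
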